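**Retrosynthetic overview**

- Numbering used throughout: ring C1–C14 with C14 = stereocentre, C1H2, C2H=C3(CH3), C4H2, C5H2, C6H=C7(CH2OH), C8H2, C9H2, C10H=C11(CH3), C12H2, C13H2. The side chain C15(CH3)=C16H–C17H2–C18H=C19(CH3)2 sits on C14.
- 21 ⇐ silyl ether 20 ⇐ acyclic hexaene 18. The only ring, the 14-membered carbocycle, is closed last at C3(sp2)–C4(sp3). One flask does it: 9-BBN hydroboration of the terminal diene, then intramolecular B-alkyl Suzuki–Miyaura coupling with the (Z)-vinyl iodide.
- Enabling feature: in the 14-membered ring the ethano bridge C4H2–C5H2 lies between two trisubstituted ring olefins whose ring bonds are cis (C2=C3 bearing CH3, C6=C7 bearing CH2OH). C4–C5–C6=C7 is therefore the retron of a 1,3-diene hydroborated at its vinyl end. C3 can hold iodine with fixed Z geometry, and the two cis olefins fold the chain ends toward each other.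
- 18 ⇐ aldehyde 17 (iodoethylidene Wittig, Z-C2=C3) ⇐ ester 16 ⇐ diene ester 14 + iododiene 4. The C7–C8 bond uses the same hydroboration/coupling tactic between two molecules; 4 comes from acrolein 1.
- 14 ⇐ (8R)-8-hydroxyfarnesyl acetate 9 by Johnson–Claisen rearrangement, which sets C14 and E-C15=C16 together by 1,3-chirality transfer. 9 ⇐ geranyl acetate 5 by allylic oxidation, catalytic asymmetric allylation and cross-metathesis.

Key step: step 15

Remark: the target SMILES is read as 14R, 2Z, 6E (CIP; ring bonds cis at C2=C3 and at C6=C7), 10E and 15E. The route is planned for this isomer.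

**Step 1**
Reactants: 1 acrolein
Product: 2 ethyl (2Z)-2-iodopenta-2,4-dienoate
Conditions: Ph3P=CHCO2Et, NIS, CH2Cl2, −20 °C; then 1, −20 °C to rt
Reagents that add atoms: ethyl (triphenylphosphoranylidene)acetate, CCOC(=O)C=P(c1ccccc1)(c1ccccc1)c1ccccc1; N-iodosuccinimide, O=C1CCC(=O)N1I
Why: Wittig olefination with the stabilised α-iodo ylide made in the flask should place the ester trans to the vinyl group and so iodine cis to it (Z), as is usual for α-halo stabilised ylides, and any minor E isomer is removed by chromatography.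

**Step 2**
Reactants: 2 ethyl (2Z)-2-iodopenta-2,4-dienoate
Product: 3 (2Z)-2-iodopenta-2,4-dien-1-ol
Conditions: iBu2AlH (2.2 equiv), CH2Cl2, −78 °C; aq. potassium sodium tartrate
Reagents that add atoms: none
Why: 1,2-reduction of the unsaturated ester by iBu2AlH at low temperature gives the allylic alcohol and leaves the C–I bond, the diene and the olefin geometry untouched.

**Step 3**
Reactants: 3 (2Z)-2-iodopenta-2,4-dien-1-ol
Product: 4 tert-butyl{[(2Z)-2-iodopenta-2,4-dien-1-yl]oxy}dimethylsilane
Conditions: TBSCl, imidazole, CH2Cl2, 0 °C to rt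
Reagents that add atoms: tert-butyldimethylsilyl chloride, CC(C)(C)[Si](C)(C)Cl
Why: Standard imidazole-promoted silylation of a primary alcohol gives an ether that survives boranes, aqueous base, iBu2AlH and ylides.

**Step 4**
Reactants: 5 geranyl acetate
Product: 6 (2E,6E)-8-hydroxy-3,7-dimethylocta-2,6-dien-1-yl acetate
Conditions: SeO2 (cat.), t-BuOOH, CH2Cl2, 0 °C to rt
Reagents that add atoms: SeO2, O=[Se]=O; tert-butyl hydroperoxide, CC(C)(C)OO
Why: Selenium dioxide allylic oxidation (ene reaction, then [2,3]-sigmatropic shift) attacks the electron-rich terminal isopropylidene group at its E methyl group, while the olefin next to the acetate is deactivated.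

**Step 5**
Reactants: 6 (2E,6E)-8-hydroxy-3,7-dimethylocta-2,6-dien-1-yl acetate
Product: 7 (2E,6E)-3,7-dimethyl-8-oxoocta-2,6-dien-1-yl acetate
Conditions: TEMPO (cat.), PhI(OAc)2, CH2Cl2, rt
Reagents that add atoms: none
Why: Oxoammonium (TEMPO) oxidation turns the allylic alcohol into the enal without E/Z isomerisation, and any aldehyde already formed in step 4 converges here.

**Step 6**
Reactants: 7 (2E,6E)-3,7-dimethyl-8-oxoocta-2,6-dien-1-yl acetate
Product: 8 (2E,6E,8R)-8-hydroxy-3,7-dimethylundeca-2,6,10-trien-1-yl acetate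
Conditions: allylSnBu3, Ti(OiPr)4 (10 mol %), (R)-BINOL (20 mol %), 4 Å molecular sieves, CH2Cl2, −20 °C; aq. NaHCO3
Reagents that add atoms: allyltributylstannane, C=CC[Sn](CCCC)(CCCC)CCCC
Why: In the Keck asymmetric allylation the (R)-BINOL–titanium Lewis acid should direct the stannane to the Re face of the α-methyl enal and so set the carbinol centre (C16) as R, with the acetate inert.

**Step 7**
Reactants: 8 (2E,6E,8R)-8-hydroxy-3,7-dimethylundeca-2,6,10-trien-1-yl acetate
Product: 9 (2E,6E,8R)-8-hydroxy-3,7,11-trimethyldodeca-2,6,10-trien-1-yl acetate [(8R)-8-hydroxyfarnesyl acetate]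
Conditions: second-generation Grubbs catalyst RuCl2(=CHPh)(H2IMes)(PCy3) (3 mol %), 2-methyl-2-butene/CH2Cl2, 40 °C, sealed vessel
Reagents that add atoms: 2-methyl-2-butene, CC=C(C)C
Why: Olefin cross-metathesis with excess 2-methyl-2-butene converts the only monosubstituted olefin into the isopropylidene group, while the trisubstituted olefins do not engage the catalyst.

**Step 8**
Reactants: 9 (8R)-8-hydroxyfarnesyl acetate
Product: 11 ethyl (3R,4E)-3-[(3E)-5-acetoxy-3-methylpent-3-en-1-yl]-4,8-dimethylnona-4,7-dienoate, via ketene acetal 10 (not isolated)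
Conditions: MeC(OEt)3 (excess), EtCO2H (cat.), 135 °C, EtOH distilled off
Reagents that add atoms: triethyl orthoacetate, CC(OCC)(OCC)OCC
Why: The Johnson–Claisen rearrangement runs through a chair transition state with the prenyl group on C16 equatorial, so the suprafacial [3,3] shift across the E-C14=C15 olefin transfers 16R to 14R and creates E-C15=C16 in the same event.

**Step 9**
Reactants: 11 ethyl (3R,4E)-3-[(3E)-5-acetoxy-3-methylpent-3-en-1-yl]-4,8-dimethylnona-4,7-dienoate
Product: 12 ethyl (3R,4E)-3-[(3E)-5-hydroxy-3-methylpent-3-en-1-yl]-4,8-dimethylnona-4,7-dienoate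
Conditions: K2CO3 (cat.), EtOH, 0 °C to rt
Reagents that add atoms: none
Why: Base-catalysed transesterification removes the primary allylic acetate, and ethanol as solvent makes exchange at the ethyl ester degenerate.

**Step 10**
Reactants: 12 ethyl (3R,4E)-3-[(3E)-5-hydroxy-3-methylpent-3-en-1-yl]-4,8-dimethylnona-4,7-dienoate
Product: 13 ethyl (3R,4E)-4,8-dimethyl-3-[(3E)-3-methyl-5-oxopent-3-en-1-yl]nona-4,7-dienoate
Conditions: TEMPO (cat.), PhI(OAc)2, CH2Cl2, rt
Reagents that add atoms: none
Why: TEMPO oxidation of the geraniol-type allylic alcohol gives the E enal without isomerisation and does not touch the ester or the skipped diene.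

**Step 11**
Reactants: 13 ethyl (3R,4E)-4,8-dimethyl-3-[(3E)-3-methyl-5-oxopent-3-en-1-yl]nona-4,7-dienoate
Product: 14 ethyl (3R,4E)-4,8-dimethyl-3-[(3E)-3-methylhexa-3,5-dien-1-yl]nona-4,7-dienoate
Conditions: MePPh3Br, NaN(SiMe3)2, THF, 0 °C; then 13, −78 °C to 0 °C
Reagents that add atoms: methyltriphenylphosphonium bromide, C[P+](c1ccccc1)(c1ccccc1)c1ccccc1.[Br-]
Why: In this Wittig methylenation the non-stabilised ylide reacts with the enal far faster than with the ester and leaves E-C10=C11 as it is.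

**Step 12**
Reactants: 14 ethyl (3R,4E)-4,8-dimethyl-3-[(3E)-3-methylhexa-3,5-dien-1-yl]nona-4,7-dienoate; 4 tert-butyl{[(2Z)-2-iodopenta-2,4-dien-1-yl]oxy}dimethylsilane
Product: 16 ethyl (3R,4E)-3-[(3E,7E)-7-{[(tert-butyldimethylsilyl)oxy]methyl}-3-methyldeca-3,7,9-trien-1-yl]-4,8-dimethylnona-4,7-dienoate, via B-alkyl-9-BBN 15 (not isolated)
Conditions: 9-BBN dimer, THF, 0 °C to rt; H2O; then 4, Pd(dppf)Cl2 (5 mol %), AsPh3, Cs2CO3, DMF/THF/H2O, rt
Reagents that add atoms: none
Why: In this B-alkyl Suzuki–Miyaura coupling 9-BBN adds only to the monosubstituted end of the 1,3-diene (boron on C8), and the derived borate couples with the vinyl iodide with retention, so C8 ends up cis to C5 as iodine was.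

**Step 13**
Reactants: 16 ethyl (3R,4E)-3-[(3E,7E)-7-{[(tert-butyldimethylsilyl)oxy]methyl}-3-methyldeca-3,7,9-trien-1-yl]-4,8-dimethylnona-4,7-dienoate
Product: 17 (3R,4E)-3-[(3E,7E)-7-{[(tert-butyldimethylsilyl)oxy]methyl}-3-methyldeca-3,7,9-trien-1-yl]-4,8-dimethylnona-4,7-dienal
Conditions: iBu2AlH (1.05 equiv), toluene, −78 °C; aq. potassium sodium tartrate
Reagents that add atoms: none
Why: Partial ester reduction stops at the aluminium hemiacetal, which is stable at −78 °C and releases the aldehyde only on work-up, while C14 (β to the carbonyl) cannot epimerise.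

**Step 14**
Reactants: 17 (3R,4E)-3-[(3E,7E)-7-{[(tert-butyldimethylsilyl)oxy]methyl}-3-methyldeca-3,7,9-trien-1-yl]-4,8-dimethylnona-4,7-dienal
Product: 18 tert-butyl{[(2E,5E,9R,11Z)-12-iodo-6-methyl-9-[(2E)-6-methylhepta-2,5-dien-2-yl]-2-(prop-2-en-1-ylidene)trideca-5,11-dien-1-yl]oxy}dimethylsilane
Conditions: EtPPh3I, n-BuLi, THF, rt; I2, −78 °C; NaN(SiMe3)2, −20 °C; then 17, −78 °C
Reagents that add atoms: ethyltriphenylphosphonium iodide, CC[P+](c1ccccc1)(c1ccccc1)c1ccccc1.[I-]; iodine, II
Why: In this Stork–Zhao-type Wittig olefination the non-stabilised α-iodo ylide reacts under kinetic control through the cis-oxaphosphetane, which puts iodine cis to C1 (Z), the geometry known for this reagent with α-unbranched aldehydes.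

**Step 15**
Reactants: 18 tert-butyl{[(2E,5E,9R,11Z)-12-iodo-6-methyl-9-[(2E)-6-methylhepta-2,5-dien-2-yl]-2-(prop-2-en-1-ylidene)trideca-5,11-dien-1-yl]oxy}dimethylsilane
Product: 20 tert-butyl{[(2Z,6E,10E,14R)-3,11-dimethyl-14-[(2E)-6-methylhepta-2,5-dien-2-yl]cyclotetradeca-2,6,10-trien-7-yl]methoxy}dimethylsilane (route numbering), via homoallylic B-alkyl-9-BBN 19 (not isolated)
Conditions: 9-BBN dimer (1.2 equiv B–H), THF, 0 °C to rt; H2O; then syringe-pump addition to Pd(dppf)Cl2 (15 mol %), AsPh3 (30 mol %), Cs2CO3 (4 equiv), DMF/THF/H2O, 45 °C, final concentration about 1 mM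
Reagents that add atoms: none
Why: 9-BBN should add only to the monosubstituted C4=C5 end of the 1,3-diene (boron on C4), since the other five C=C bonds of 18 are trisubstituted or carry iodine, and this gives the homoallylic borane 19 with C6=C7 untouched. Base then converts 19 into its borate, zerovalent palladium inserts into the C3–I bond with retention, the primary alkyl group passes from boron to palladium and reductive elimination forms C3–C4; the closest known reaction type is the macrocyclising B-alkyl Suzuki–Miyaura coupling of a vinyl iodide with a 9-BBN-derived alkylborane. The one ring closed is the 14-membered carbocycle, formed end-to-end through a 15-membered palladacycle with C2=C3 ending up endocyclic. No stereocentre is created; C14 is not epimerisable and is carried through, and the Z geometry at C2=C3 and the E geometry at C6=C7 are retained because no elementary step breaks these π bonds. The step needs ring closure to outrun oligomerisation, β-hydride elimination and 5-exo carbopalladation onto C15=C16, which slow addition into a dilute catalyst solution, the dppf/AsPh3 ligand pair (fast reductive elimination) and the fold imposed by the two olefins with cis ring bonds on either side of C4–C5 should secure. In one flask the operation thus selects one of six C=C bonds, completes the 1,5-diene C2=C3–C4–C5–C6=C7 and turns an acyclic polyene into the complete ring skeleton.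

**Step 16**
Reactants: 20 tert-butyl{[(2Z,6E,10E,14R)-3,11-dimethyl-14-[(2E)-6-methylhepta-2,5-dien-2-yl]cyclotetradeca-2,6,10-trien-7-yl]methoxy}dimethylsilane
Product: 21 [(2Z,6E,10E,14R)-3,11-dimethyl-14-[(2E)-6-methylhepta-2,5-dien-2-yl]cyclotetradeca-2,6,10-trien-7-yl]methanol (route numbering), the target
Conditions: Bu4NF, THF, 0 °C to rt
Reagents that add atoms: none
Why: Fluoride-induced cleavage of the primary silyl ether is selective for silicon and leaves the five olefins and C14 unchanged.

**Compound list**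

1 | acrolein | C=CC=O | starting material
2 | ethyl (2Z)-2-iodopenta-2,4-dienoate | C=C/C=C(\I)C(=O)OCC | intermediate
3 | (2Z)-2-iodopenta-2,4-dien-1-ol | C=C/C=C(\I)CO | intermediate
4 | tert-butyl{[(2Z)-2-iodopenta-2,4-dien-1-yl]oxy}dimethylsilane | C=C/C=C(\I)CO[Si](C)(C)C(C)(C)C | intermediate
5 | geranyl acetate, (2E)-3,7-dimethylocta-2,6-dien-1-yl acetate | CC(C)=CCC/C(C)=C/COC(C)=O | starting material
6 | (2E,6E)-8-hydroxy-3,7-dimethylocta-2,6-dien-1-yl acetate | OC/C(C)=C/CC/C(C)=C/COC(C)=O | intermediate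
7 | (2E,6E)-3,7-dimethyl-8-oxoocta-2,6-dien-1-yl acetate | O=C/C(C)=C/CC/C(C)=C/COC(C)=O | intermediate
8 | (2E,6E,8R)-8-hydroxy-3,7-dimethylundeca-2,6,10-trien-1-yl acetate | C=CC[C@@H](O)/C(C)=C/CC/C(C)=C/COC(C)=O | intermediate
9 | (2E,6E,8R)-8-hydroxy-3,7,11-trimethyldodeca-2,6,10-trien-1-yl acetate | CC(C)=CC[C@@H](O)/C(C)=C/CC/C(C)=C/COC(C)=O | intermediate
10 | (2E,6E,8R)-8-[(1-ethoxyethenyl)oxy]-3,7,11-trimethyldodeca-2,6,10-trien-1-yl acetate (ketene acetal, not isolated) | CC(C)=CC[C@@H](OC(=C)OCC)/C(C)=C/CC/C(C)=C/COC(C)=O | intermediate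
11 | ethyl (3R,4E)-3-[(3E)-5-acetoxy-3-methylpent-3-en-1-yl]-4,8-dimethylnona-4,7-dienoate | CCOC(=O)C[C@@H](CC/C(C)=C/COC(C)=O)/C(C)=C/CC=C(C)C | intermediate
12 | ethyl (3R,4E)-3-[(3E)-5-hydroxy-3-methylpent-3-en-1-yl]-4,8-dimethylnona-4,7-dienoate | CCOC(=O)C[C@@H](CC/C(C)=C/CO)/C(C)=C/CC=C(C)C | intermediate
13 | ethyl (3R,4E)-4,8-dimethyl-3-[(3E)-3-methyl-5-oxopent-3-en-1-yl]nona-4,7-dienoate | CCOC(=O)C[C@@H](CC/C(C)=C/C=O)/C(C)=C/CC=C(C)C | intermediate
14 | ethyl (3R,4E)-4,8-dimethyl-3-[(3E)-3-methylhexa-3,5-dien-1-yl]nona-4,7-dienoate | CCOC(=O)C[C@@H](CC/C(C)=C/C=C)/C(C)=C/CC=C(C)C | intermediate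
15 | ethyl (3R,4E)-3-[(3E)-6-(9-borabicyclo[3.3.1]nonan-9-yl)-3-methylhex-3-en-1-yl]-4,8-dimethylnona-4,7-dienoate (not isolated) | CCOC(=O)C[C@@H](CC/C(C)=C/CCB1C2CCCC1CCC2)/C(C)=C/CC=C(C)C | intermediate
16 | ethyl (3R,4E)-3-[(3E,7E)-7-{[(tert-butyldimethylsilyl)oxy]methyl}-3-methyldeca-3,7,9-trien-1-yl]-4,8-dimethylnona-4,7-dienoate | CCOC(=O)C[C@@H](CC/C(C)=C/CC/C(CO[Si](C)(C)C(C)(C)C)=C\C=C)/C(C)=C/CC=C(C)C | intermediate
17 | (3R,4E)-3-[(3E,7E)-7-{[(tert-butyldimethylsilyl)oxy]methyl}-3-methyldeca-3,7,9-trien-1-yl]-4,8-dimethylnona-4,7-dienal | O=CC[C@@H](CC/C(C)=C/CC/C(CO[Si](C)(C)C(C)(C)C)=C\C=C)/C(C)=C/CC=C(C)C | intermediate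
18 | tert-butyl{[(2E,5E,9R,11Z)-12-iodo-6-methyl-9-[(2E)-6-methylhepta-2,5-dien-2-yl]-2-(prop-2-en-1-ylidene)trideca-5,11-dien-1-yl]oxy}dimethylsilane | C/C(I)=C/C[C@@H](CC/C(C)=C/CC/C(CO[Si](C)(C)C(C)(C)C)=C\C=C)/C(C)=C/CC=C(C)C | intermediate
19 | the C4 B-alkyl-9-BBN derived from 18: 2-[3-(9-borabicyclo[3.3.1]nonan-9-yl)propylidene] analogue of 18 (not isolated) | C/C(I)=C/C[C@@H](CC/C(C)=C/CC/C(CO[Si](C)(C)C(C)(C)C)=C\CCB1C2CCCC1CCC2)/C(C)=C/CC=C(C)C | intermediate
20 | tert-butyl{[(2Z,6E,10E,14R)-3,11-dimethyl-14-[(2E)-6-methylhepta-2,5-dien-2-yl]cyclotetradeca-2,6,10-trien-7-yl]methoxy}dimethylsilane (route numbering) | CC(C)=CC/C=C(\C)[C@H]1C/C=C(/C)CC/C=C(/CO[Si](C)(C)C(C)(C)C)CC/C=C(\C)CC1 | intermediate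
21 | [(2Z,6E,10E,14R)-3,11-dimethyl-14-[(2E)-6-methylhepta-2,5-dien-2-yl]cyclotetradeca-2,6,10-trien-7-yl]methanol (route numbering) | CC(C)=CC/C=C(\C)[C@H]1C/C=C(/C)CC/C=C(/CO)CC/C=C(\C)CC1 | target

**Step count**

Total step count: 16 (steps 1–3 for fragment 4, steps 4–16 for the main line).
Longest linear sequence: 13 steps (steps 4–16, from geranyl acetate 5).

**Steps most likely to fail**

**1. Step 15.**
- What may go wrong: at high dilution the transfer of the alkyl group from boron to palladium may become slow. Intermolecular coupling (oligomerisation), protodeboronation, β-hydride elimination or 5-exo carbopalladation of the vinylpalladium species onto C15=C16 could then take over.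
- Fallback: it sets out from 18 (through 19) and comes back at 20.
- Borane 19, made as in step 15, would be oxidised (NaBO3·4H2O, THF/H2O) to the homoallylic C4 alcohol F1.
- Iodination (I2, PPh3, imidazole) would give the primary C4 iodide F2.
- Activated Zn dust in THF should insert only into the sp3 C–I bond and give the alkylzinc iodide F3.
- Slow addition of F3 to Pd(dppf)Cl2 in THF would close the same C3–C4 bond by an intramolecular Negishi coupling. This separates metalation from ring closure, needs no aqueous base and relies on the much faster transmetalation from zinc.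

**2. Step 14.**
- What may go wrong: the α-iodo ylide may decompose or lose iodine before it meets the aldehyde. The aldehyde may be enolised, and Z selectivity may erode.
- Fallback: it sets out from 17 and comes back at 20.
- Corey–Fuchs-type dibromoolefination (CBr4, PPh3, Et3N, CH2Cl2, 0 °C) would give the 1,1-dibromoalkene F4.
- A trans-selective Negishi mono-methylation (MeZnCl, Pd(DPEphos)Cl2 cat., THF, 0 °C) should react first at the less hindered C–Br bond trans to C1 and give the (Z)-vinyl bromide F5.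
- F5 would take the place of 18 in step 15. Hydroboration with 9-BBN gives the B-alkyl-9-BBN F6, which is cyclised under the conditions of step 15 at a somewhat higher temperature.

**3. Step 6.**
- What may go wrong: the α-branched enal may turn over slowly on the titanium catalyst, and facial selectivity may be poor. This would lower the enantiomeric purity of everything that follows.
- Fallback: it sets out from 7 and comes back at 8.
- Barbier allylation (allyl bromide, indium powder, THF/H2O) would give the racemic homoallylic alcohol F7.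
- Buffered Dess–Martin oxidation would give the allyl dienone F8.
- Corey–Bakshi–Shibata reduction ((S)-2-methyl-CBS-oxazaborolidine cat., catecholborane, toluene, −78 °C), with the α-methylalkenyl group acting as the large substituent, should give 8 with the 8R configuration. Stereocontrol thus moves from C–C bond formation to ketone reduction.

**Further compounds**

F1 | step 15 | C4 alcohol: 2-(3-hydroxypropylidene) analogue of 18 | C/C(I)=C/C[C@@H](CC/C(C)=C/CC/C(CO[Si](C)(C)C(C)(C)C)=C\CCO)/C(C)=C/CC=C(C)C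
F2 | step 15 | C4 iodide: 2-(3-iodopropylidene) analogue of 18 | C/C(I)=C/C[C@@H](CC/C(C)=C/CC/C(CO[Si](C)(C)C(C)(C)C)=C\CCI)/C(C)=C/CC=C(C)C
F3 | step 15 | C4 alkylzinc iodide derived from F2 | C/C(I)=C/C[C@@H](CC/C(C)=C/CC/C(CO[Si](C)(C)C(C)(C)C)=C\CC[Zn]I)/C(C)=C/CC=C(C)C
F4 | step 14 | 1,1-dibromoalkene derived from 17 | BrC(Br)=CC[C@@H](CC/C(C)=C/CC/C(CO[Si](C)(C)C(C)(C)C)=C\C=C)/C(C)=C/CC=C(C)C
F5 | step 14 | (Z)-vinyl bromide, the bromo analogue of 18 | C/C(Br)=C/C[C@@H](CC/C(C)=C/CC/C(CO[Si](C)(C)C(C)(C)C)=C\C=C)/C(C)=C/CC=C(C)C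
F6 | step 14 | C4 B-alkyl-9-BBN derived from F5 | C/C(Br)=C/C[C@@H](CC/C(C)=C/CC/C(CO[Si](C)(C)C(C)(C)C)=C\CCB1C2CCCC1CCC2)/C(C)=C/CC=C(C)C
F7 | step 6 | racemic (2E,6E)-8-hydroxy-3,7-dimethylundeca-2,6,10-trien-1-yl acetate | C=CCC(O)/C(C)=C/CC/C(C)=C/COC(C)=O
F8 | step 6 | (2E,6E)-3,7-dimethyl-8-oxoundeca-2,6,10-trien-1-yl acetate | C=CCC(=O)/C(C)=C/CC/C(C)=C/COC(C)=O
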